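The six-membered ring is opened at C2–C3 and C5–C6, which gives a C6–C1–C2 malonyl unit and the C3–C4–C5 diketone 29. Geranyl is then cut at C6'=C7', C4'–C5' and last at C2'=C3', and the C1 prenyl is cut at C2''=C3''.
Enabling feature: ring carbon C1 lies between the carbonyls C2 and C6 and carries two arms that are identical through CH2–CH=C (C1'–C3' of geranyl, C1''–C3'' of prenyl). It therefore maps onto a prochiral malonate carbon with two CH2CHO arms and two unlike esters.
Forward: malonate, diallylmalonate, dialdehyde 6. One formyl group is olefinated (C2'=C3') and the other becomes prenyl. The enoate is grown to geranyl by reduction, bromide formation, C2 homologation and Wittig reaction, and the only ring is closed last by a [3+3] acylation/Dieckmann sequence.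
Stereochemistry: C1 is set in step 4 by the 8-phenylmenthyl phosphonate, which takes one of the two enantiotopic arms and also fixes the E geometry of C2'=C3'. C1 is quaternary and cannot epimerise.
The configuration reaches the ring because the two ester carbonyls react in a fixed order. The tert-butyl ester carbon becomes C2 (bonded to the prenyl-bearing C3) and the methyl ester carbon becomes C6 (bonded to the benzoyl-bearing C5).

Key step: step 4

Auxiliary: its enantiomer is chosen to favour the arm that leads to (R)-11; one calibration run settles which that is.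
Remark: kolanone is an enolised β-triketone. Compound 33 is written as the tautomer of the target SMILES; the tautomers interconvert freely and C1 is not affected.

Step 1
Reactants: 1 tert-butyl methyl malonate; 2 allyl bromide
Product: 4 tert-butyl methyl 2,2-diallylmalonate, via monoallyl malonate 3 (not isolated)
Conditions: NaH (2.3 equiv), 2 (2.5 equiv), THF, 0 → 50 °C
Reagents that add atoms: none
Why: Double SN2 malonate alkylation, in which a hydride base avoids ester exchange and both acidic hydrogens are replaced, leaving an achiral but prochiral quaternary carbon.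

Step 2
Reactants: 4 tert-butyl methyl 2,2-diallylmalonate
Product: 6 tert-butyl methyl 2,2-bis(2-oxoethyl)malonate, via bis-ozonide 5 (not isolated)
Conditions: O3, CH2Cl2, −78 °C; then Me2S, −78 °C → rt
Reagents that add atoms: ozone, [O-][O+]=O
Why: Ozonolysis with reductive work-up cleaves both terminal alkenes to formylmethyl arms, as is well known for dialkyl diallylmalonates, and the esters are inert.

Step 3
Reactants: 7 8-phenylmenthol; 8 triethyl 2-phosphonopropionate
Product: 9 8-phenylmenthyl 2-(diethoxyphosphoryl)propanoate
Conditions: 8 (2 equiv), DMAP (0.3 equiv), toluene, reflux, EtOH distilled off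
Reagents that add atoms: none
Why: DMAP-catalysed transesterification of a phosphono ester (elimination–addition through the phosphono ketene) exchanges only the carboxylic ester; the carbinol C–O bond of 7 is untouched, and the epimer mixture at the P-bearing carbon is irrelevant because that carbon becomes planar on deprotonation.

Step 4
Reactants: 6 tert-butyl methyl 2,2-bis(2-oxoethyl)malonate; 9 8-phenylmenthyl 2-(diethoxyphosphoryl)propanoate (auxiliary enantiomer as required for (R)-11)
Product: 11 1-tert-butyl 3-methyl (2R)-2-(2-oxoethyl)-2-[(2E)-3-methyl-4-oxo-4-(8-phenylmenthyloxy)but-2-enyl]malonate, via potassium phosphonoenolate 10 (not isolated)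
Conditions: 9 (1.15 equiv), KN(SiMe3)2 (1.1 equiv), 18-crown-6 (3 equiv), THF, −78 °C; then 6 (1.0 equiv), −78 → −40 °C; cold 0.5 M HCl
Reagents that add atoms: none
Why: The phosphonoenolate 10 adds reversibly to a formyl group of 6, the adduct closes to an oxaphosphetane in the product-determining step and this collapses with loss of diethyl phosphate, so the diethyl phosphonate and the bulky ester should favour the E-enoate with the ester trans to C1'H2. The closest known reaction type is the asymmetric Horner–Wadsworth–Emmons desymmetrisation of dialdehydes with enantiotopic formyl groups by 8-phenylmenthyl dialkylphosphonoacetates under KN(SiMe3)2/18-crown-6, and no ring is closed. The malonate carbon becomes the only new stereocentre (R) purely through the choice of arm: the phenyl ring of the auxiliary covers one face of the enolate, the E pathway then demands one face of the aldehyde, and in the two arms that face is flanked either by CO2tBu or by CO2Me. The step needs arm selectivity, E geometry and mono-olefination; the tert-butyl/methyl size gap supplies the first, and because the prochiral carbon lies β to the formyl groups this is backed up in two ways. A small excess of 10 drains the minor mono-adduct, whose free arm is the fast-reacting one, into the bis-enoate that is no longer stereogenic at carbon (kinetic amplification), and the two mono-adducts are diastereomers owing to the auxiliary, so chromatography can raise the purity further and also remove any Z isomer. The quaternary carbon bears no hydrogen and cannot epimerise.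

Step 5
Reactants: 11 (R)-aldehyde enoate
Product: 12 1-tert-butyl 3-methyl (2S)-2-(3-methylbut-2-enyl)-2-[(2E)-3-methyl-4-oxo-4-(8-phenylmenthyloxy)but-2-enyl]malonate
Conditions: iPrPPh3I (1.1 equiv), n-BuLi (1.05 equiv), THF, 0 °C; then 11, −78 → 0 °C
Reagents that add atoms: isopropyltriphenylphosphonium iodide, CC(C)[P+](c1ccccc1)(c1ccccc1)c1ccccc1.[I-]
Why: Wittig olefination, in which the non-stabilised ylide takes the aldehyde far faster than it can add to the hindered α-methyl enoate or to the esters, so one equivalent at low temperature turns only CH2CHO into prenyl (the descriptor changes to S by priority only).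

Step 6
Reactants: 12 (S)-triester
Product: 13 (2S)-2-(tert-butoxycarbonyl)-5-methyl-2-[(2E)-3-methyl-4-oxo-4-(8-phenylmenthyloxy)but-2-enyl]hex-4-enoic acid
Conditions: LiOH·H2O (5 equiv), THF/MeOH/H2O, rt → 40 °C; then 0.5 M HCl, 0 °C, to pH 3
Reagents that add atoms: lithium hydroxide, [Li+].[OH-]
Why: Selective saponification, since only the methyl ester has an unhindered alkoxy group while the tert-butyl and 8-phenylmenthyl esters resist hydroxide; it masks this carbonyl as a carboxylate because a malonate methyl ester would not survive the hydride of step 7.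

Step 7
Reactants: 13 (S)-half-acid enoate
Product: 14 (2S)-2-(tert-butoxycarbonyl)-2-[(2E)-4-hydroxy-3-methylbut-2-enyl]-5-methylhex-4-enoic acid
Conditions: iBu2AlH (4.5 equiv), CH2Cl2, −78 → −40 °C; aq. potassium sodium tartrate, then citric acid to pH 3
Reagents that add atoms: none
Why: 1,2-Reduction of an enoate to the allylic alcohol with iBu2AlH, in which the first equivalent converts the acid into an aluminium carboxylate that, like the tert-butyl ester, is inert at low temperature, so only the conjugated ester is reduced, the E alkene is kept and auxiliary 7 is released and separated from the acid by extraction.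

Step 8
Reactants: 14 (S)-hydroxy acid
Product: 15 1-tert-butyl 3-methyl (2S)-2-[(2E)-4-hydroxy-3-methylbut-2-enyl]-2-(3-methylbut-2-enyl)malonate
Conditions: MeI (1.5 equiv), KHCO3 (2 equiv), DMF, rt
Reagents that add atoms: iodomethane, CI
Why: Carboxylate O-alkylation (SN2) under a base too weak to deprotonate the alcohol restores the methyl ester that must accept the final ring closure.

Step 9
Reactants: 15 (S)-allylic alcohol
Product: 16 1-tert-butyl 3-methyl (2S)-2-[(2E)-4-bromo-3-methylbut-2-enyl]-2-(3-methylbut-2-enyl)malonate
Conditions: CBr4 (1.3 equiv), PPh3 (1.3 equiv), CH2Cl2, −20 → 0 °C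
Reagents that add atoms: tetrabromomethane, BrC(Br)(Br)Br
Why: The Appel reaction converts a primary allylic alcohol into the bromide under neutral conditions without allylic transposition or loss of alkene geometry, and it tolerates the esters and the prenyl group.

Step 10
Reactants: 17 acetaldehyde; 18 cyclohexylamine
Product: 19 (E)-N-cyclohexylethanimine
Conditions: Et2O, 0 °C; anhydrous K2CO3; distillation
Reagents that add atoms: none
Why: Simple imine condensation gives the standard acetaldehyde enolate equivalent for directed alkylation.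

Step 11
Reactants: 16 (S)-allylic bromide; 19 (E)-N-cyclohexylethanimine
Product: 22 1-tert-butyl 3-methyl (2S)-2-[(2E)-3-methyl-6-oxohex-2-enyl]-2-(3-methylbut-2-enyl)malonate, via lithio imine 20 (not isolated), via alkylated imine 21 (not isolated)
Conditions: 19 (1.4 equiv), LiN(iPr)2 (1.3 equiv), THF, 0 °C; then 16, −78 → −20 °C; then aq. tartaric acid, 0 °C → rt
Reagents that add atoms: water, O
Why: Metalloenamine (aza-enolate) alkylation forms C4'–C5' by SN2 at the very reactive primary allylic bromide, a known two-carbon homologation of geranyl-type bromides that has no α/γ ambiguity and is faster than attack on the two esters shielded by the quaternary carbon; mild acid then frees the aldehyde.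

Step 12
Reactants: 22 (S)-aldehyde
Product: 23 1-tert-butyl 3-methyl (2S)-2-[(2E)-3,7-dimethylocta-2,6-dienyl]-2-(3-methylbut-2-enyl)malonate
Conditions: iPrPPh3I (1.2 equiv), n-BuLi (1.15 equiv), THF, 0 °C; then 22, −78 → 0 °C
Reagents that add atoms: isopropyltriphenylphosphonium iodide, CC(C)[P+](c1ccccc1)(c1ccccc1)c1ccccc1.[I-]
Why: A second isopropylidene Wittig olefination closes the geranyl chain at C6'=C7', where no geometry issue arises, and leaves the esters untouched.

Step 13
Reactants: 23 (S)-geranyl prenyl malonate
Product: 25 (2R,4E)-2-(methoxycarbonyl)-5,9-dimethyl-2-(3-methylbut-2-enyl)deca-4,8-dienoic acid, via trimethylsilyl ester 24 (not isolated)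
Conditions: Me3SiOTf (3 equiv), 2,6-lutidine (4.5 equiv), CH2Cl2, 0 °C → rt; then aq. NaH2PO4
Reagents that add atoms: none
Why: Silyl triflate mediated tert-butyl ester cleavage (loss of isobutene, then hydrolysis of the silyl ester) runs in a buffered medium with no free strong acid, which avoids the protonation of the trisubstituted alkenes and the lactonisation that acidolysis would risk, and the methyl ester is unaffected.

Step 14
Reactants: 26 1-phenylbutane-1,3-dione; 27 prenyl bromide
Product: 29 7-methyl-1-phenyloct-6-ene-1,3-dione, via dilithio benzoylacetone 28 (not isolated)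
Conditions: LiN(iPr)2 (2.1 equiv), THF, 0 °C; then 27 (1.0 equiv), −78 → 0 °C; 1 M HCl
Reagents that add atoms: none
Why: Classical γ-alkylation of a β-diketone dianion, whose terminal carbanion is the more reactive site and takes the allylic bromide by SN2.

Step 15
Reactants: 25 (R)-half-acid methyl ester; 29 7-methyl-1-phenyloct-6-ene-1,3-dione
Product: 33 kolanone, via acid chloride 30 (not isolated), via dilithio diketone 31 (not isolated), via open-chain triketo ester 32 (not isolated)
Conditions: (a) 25, 1-chloro-N,N,2-trimethylprop-1-enylamine (1.05 equiv), CH2Cl2, 0 °C → rt, solvent changed to THF; (b) 29 (2.2 equiv), LiN(iPr)2 (4.4 equiv), THF, 0 °C; (c) a into b, −78 °C, then → rt (40 °C if needed); cold 0.5 M HCl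
Reagents that add atoms: none
Why: γ-Acylation of a β-diketone dianion followed by Dieckmann condensation, in which the acid chloride is made under neutral conditions, the prenyl-bearing terminal carbanion of 31 takes it (C2–C3), a second equivalent of 31 re-deprotonates the product, and on warming the central carbon closes on the methyl ester (C5–C6, six-membered ring, helped by the gem-dialkyl effect) with the strongly acidic enolised trione as the thermodynamic sink; no bond to C1 is made or broken, so its configuration is carried over as R.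

Compound list
1 | tert-butyl methyl malonate | COC(=O)CC(=O)OC(C)(C)C | starting material
2 | allyl bromide | C=CCBr | starting material
3 | tert-butyl methyl 2-allylmalonate (racemic) | COC(=O)C(CC=C)C(=O)OC(C)(C)C | intermediate
4 | tert-butyl methyl 2,2-diallylmalonate | COC(=O)C(CC=C)(CC=C)C(=O)OC(C)(C)C | intermediate
5 | bis(1,2,4-trioxolane) of 4 (bis-ozonide, stereoisomer mixture) | COC(=O)C(CC1OCOO1)(CC1OCOO1)C(=O)OC(C)(C)C | intermediate
6 | tert-butyl methyl 2,2-bis(2-oxoethyl)malonate | COC(=O)C(CC=O)(CC=O)C(=O)OC(C)(C)C | intermediate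
7 | 8-phenylmenthol (one enantiomer; the structures of 7 and 9–13 do not show the hand of the auxiliary) | CC1CCC(C(C1)O)C(C)(C)c2ccccc2 | starting material
8 | triethyl 2-phosphonopropionate (racemic) | CCOC(=O)C(C)P(=O)(OCC)OCC | starting material
9 | 8-phenylmenthyl 2-(diethoxyphosphoryl)propanoate (both epimers at the P-bearing carbon) | CC1CCC(C(C1)OC(=O)C(C)P(=O)(OCC)OCC)C(C)(C)c2ccccc2 | intermediate
10 | potassium phosphonoenolate of 9 | CC1CCC(C(C1)OC(=O)[C-](C)P(=O)(OCC)OCC)C(C)(C)c2ccccc2.[K+] | intermediate
11 | 1-tert-butyl 3-methyl (2R)-2-(2-oxoethyl)-2-[(2E)-3-methyl-4-oxo-4-(8-phenylmenthyloxy)but-2-enyl]malonate | CC1CCC(C(C1)OC(=O)/C(C)=C/C[C@](C(=O)OC)(CC=O)C(=O)OC(C)(C)C)C(C)(C)c2ccccc2 | intermediate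
12 | 1-tert-butyl 3-methyl (2S)-2-(3-methylbut-2-enyl)-2-[(2E)-3-methyl-4-oxo-4-(8-phenylmenthyloxy)but-2-enyl]malonate | CC1CCC(C(C1)OC(=O)/C(C)=C/C[C@](C(=O)OC)(CC=C(C)C)C(=O)OC(C)(C)C)C(C)(C)c2ccccc2 | intermediate
13 | (2S)-2-(tert-butoxycarbonyl)-5-methyl-2-[(2E)-3-methyl-4-oxo-4-(8-phenylmenthyloxy)but-2-enyl]hex-4-enoic acid | CC1CCC(C(C1)OC(=O)/C(C)=C/C[C@](C(=O)O)(CC=C(C)C)C(=O)OC(C)(C)C)C(C)(C)c2ccccc2 | intermediate
14 | (2S)-2-(tert-butoxycarbonyl)-2-[(2E)-4-hydroxy-3-methylbut-2-enyl]-5-methylhex-4-enoic acid | OC/C(C)=C/C[C@](C(=O)O)(CC=C(C)C)C(=O)OC(C)(C)C | intermediate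
15 | 1-tert-butyl 3-methyl (2S)-2-[(2E)-4-hydroxy-3-methylbut-2-enyl]-2-(3-methylbut-2-enyl)malonate | OC/C(C)=C/C[C@](C(=O)OC)(CC=C(C)C)C(=O)OC(C)(C)C | intermediate
16 | 1-tert-butyl 3-methyl (2S)-2-[(2E)-4-bromo-3-methylbut-2-enyl]-2-(3-methylbut-2-enyl)malonate | BrC/C(C)=C/C[C@](C(=O)OC)(CC=C(C)C)C(=O)OC(C)(C)C | intermediate
17 | acetaldehyde | CC=O | starting material
18 | cyclohexylamine | NC1CCCCC1 | starting material
19 | (E)-N-cyclohexylethanimine | C/C=N/C1CCCCC1 | intermediate
20 | lithium aza-enolate of 19 | [Li+].C=C[N-]C1CCCCC1 | intermediate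
21 | N-cyclohexyl imine of aldehyde 22 | C1CCCCC1/N=C/CC/C(C)=C/C[C@](C(=O)OC)(CC=C(C)C)C(=O)OC(C)(C)C | intermediate
22 | 1-tert-butyl 3-methyl (2S)-2-[(2E)-3-methyl-6-oxohex-2-enyl]-2-(3-methylbut-2-enyl)malonate | O=CCC/C(C)=C/C[C@](C(=O)OC)(CC=C(C)C)C(=O)OC(C)(C)C | intermediate
23 | 1-tert-butyl 3-methyl (2S)-2-[(2E)-3,7-dimethylocta-2,6-dienyl]-2-(3-methylbut-2-enyl)malonate | CC(C)=CCC/C(C)=C/C[C@](C(=O)OC)(CC=C(C)C)C(=O)OC(C)(C)C | intermediate
24 | 1-methyl 3-trimethylsilyl (2S)-2-geranyl-2-prenylmalonate | CC(C)=CCC/C(C)=C/C[C@](C(=O)OC)(CC=C(C)C)C(=O)O[Si](C)(C)C | intermediate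
25 | (2R,4E)-2-(methoxycarbonyl)-5,9-dimethyl-2-(3-methylbut-2-enyl)deca-4,8-dienoic acid | CC(C)=CCC/C(C)=C/C[C@](C(=O)OC)(CC=C(C)C)C(=O)O | intermediate
26 | 1-phenylbutane-1,3-dione (benzoylacetone) | CC(=O)CC(=O)c1ccccc1 | starting material
27 | prenyl bromide (1-bromo-3-methylbut-2-ene) | CC(C)=CCBr | starting material
28 | dilithio dianion of 26 | [Li+].[Li+].[CH2-]C(=O)[CH-]C(=O)c1ccccc1 | intermediate
29 | 7-methyl-1-phenyloct-6-ene-1,3-dione | CC(C)=CCCC(=O)CC(=O)c1ccccc1 | intermediate
30 | methyl (2S,4E)-2-(chlorocarbonyl)-5,9-dimethyl-2-(3-methylbut-2-enyl)deca-4,8-dienoate | CC(C)=CCC/C(C)=C/C[C@](C(=O)OC)(CC=C(C)C)C(=O)Cl | intermediate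
31 | dilithio dianion of 29 (carbanions at C2 and C4) | [Li+].[Li+].CC(C)=CC[CH-]C(=O)[CH-]C(=O)c1ccccc1 | intermediate
32 | methyl (2R)-2-geranyl-3,5,7-trioxo-7-phenyl-2,4-diprenylheptanoate (epimers at C4, enolised) | CC(C)=CCC/C(C)=C/C[C@](C(=O)OC)(CC=C(C)C)C(=O)C(CC=C(C)C)C(=O)CC(=O)c1ccccc1 | intermediate
33 | kolanone (R at ring carbon C1 for the tautomer drawn; C1 geranyl and prenyl, C3 prenyl, C5 benzoyl as its enol) | CC(C)=CCC/C(C)=C/C[C@]1(CC=C(C)C)C(=O)C(CC=C(C)C)=C(O)/C(=C(\O)c2ccccc2)C1=O | target

Total step count: 15. Longest linear sequence: 12 steps (1, 2, 4–9, 11–13, 15).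

Steps most likely to fail

Step 4. Discrimination between the two formylmethyl arms may be weak. The prochiral carbon sits one atom farther from the reacting carbonyl than the stereocentres of the best-behaved dialdehydes. The E/Z control of an α-methyl phosphonate may also erode under dissociating conditions.

The fallback sets out from 1 and returns at 23. It builds the quaternary centre by enantioselective phase-transfer alkylation instead of desymmetrisation.
- Saponification of 1 (KOH, MeOH) gives mono-tert-butyl malonate F1.
- Esterification with 2,2-diphenylethanol (EDC, DMAP) gives 2,2-diphenylethyl tert-butyl malonate F2.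
- NaH and 27 give the racemic α-prenyl malonate F3.
- Alkylation with geranyl bromide under 50% aq. KOH/toluene at −40 °C, with the appropriate enantiomer of a C2-symmetric N-spiro binaphthyl ammonium bromide carrying 3,4,5-trifluorophenyl groups, gives the (S)-geranyl prenyl malonate F4. The enolate face is read from the two unlike esters and not from the two alkyl chains.
- KOH/MeOH removes the primary ester to give the (S)-half-acid tert-butyl ester F5, and MeI/KHCO3 leads to 23.

Step 15. Acylation of a secondary carbanion by a carbonyl next to a quaternary carbon may be slow. Acylation at oxygen, proton transfer or attack on the methyl ester could then compete, and the closure may go through enol oxygen instead of carbon.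

The fallback sets out from 30 and returns at 32. It replaces the acylation by an aldol addition and an oxidation.
- LiAlH(OtBu)3 in THF at −78 °C reduces 30 to the (R)-formyl ester F6.
- The dianion 31 adds through its terminal carbon to this far more accessible aldehyde at −78 °C to give the aldol F7 as a diastereomer mixture.
- Periodinane oxidation (DMP, CH2Cl2) gives 32, which is now isolated and closed to 33 with NaH in THF.

Step 11. The strongly basic aza-enolate may attack the methyl ester, may be alkylated twice or may self-condense.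

The fallback sets out from 16 and returns at 23, bypassing 22 and step 12. It uses a sulfone-stabilised prenyl anion.
- PhSO2Na and 27 in DMF give prenyl phenyl sulfone F8.
- Its lithio derivative (n-BuLi, THF/DMPU, −78 °C) is alkylated at the α-carbon by 16 to give the sulfone F9.
- Buffered sodium amalgam, Na(Hg)/Na2HPO4 in MeOH/THF at −20 °C, tolerates the esters and removes the sulfonyl group to give 23.
- Partial migration of the C6'=C7' alkene during this reduction is the reason this sequence is kept in reserve.

Further compounds
F1 | step 4 | mono-tert-butyl malonate | CC(C)(C)OC(=O)CC(=O)O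
F2 | step 4 | 2,2-diphenylethyl tert-butyl malonate | CC(C)(C)OC(=O)CC(=O)OCC(c1ccccc1)c1ccccc1
F3 | step 4 | 2,2-diphenylethyl tert-butyl 2-(3-methylbut-2-enyl)malonate (racemic) | CC(C)=CCC(C(=O)OCC(c1ccccc1)c1ccccc1)C(=O)OC(C)(C)C
F4 | step 4 | 1-tert-butyl 3-(2,2-diphenylethyl) (2S)-2-[(2E)-3,7-dimethylocta-2,6-dienyl]-2-(3-methylbut-2-enyl)malonate | CC(C)=CCC/C(C)=C/C[C@](C(=O)OCC(c1ccccc1)c1ccccc1)(CC=C(C)C)C(=O)OC(C)(C)C
F5 | step 4 | (2S,4E)-2-(tert-butoxycarbonyl)-5,9-dimethyl-2-(3-methylbut-2-enyl)deca-4,8-dienoic acid | CC(C)=CCC/C(C)=C/C[C@](C(=O)O)(CC=C(C)C)C(=O)OC(C)(C)C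
F6 | step 15 | methyl (2R,4E)-2-formyl-5,9-dimethyl-2-(3-methylbut-2-enyl)deca-4,8-dienoate | CC(C)=CCC/C(C)=C/C[C@](C(=O)OC)(CC=C(C)C)C=O
F7 | step 15 | methyl (2R)-2-geranyl-3-hydroxy-5,7-dioxo-7-phenyl-2,4-diprenylheptanoate (mixture at C3 and C4) | CC(C)=CCC/C(C)=C/C[C@](C(=O)OC)(CC=C(C)C)C(O)C(CC=C(C)C)C(=O)CC(=O)c1ccccc1
F8 | step 11 | 3-methylbut-2-enyl phenyl sulfone | CC(C)=CCS(=O)(=O)c1ccccc1
F9 | step 11 | 1-tert-butyl 3-methyl (2S)-2-[(2E)-3,7-dimethyl-5-(phenylsulfonyl)octa-2,6-dienyl]-2-(3-methylbut-2-enyl)malonate (mixture at C5') | CC(C)=CC(C/C(C)=C/C[C@](C(=O)OC)(CC=C(C)C)C(=O)OC(C)(C)C)S(=O)(=O)c1ccccc1
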